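Everything hinges on cutting ring A at C1–C10 (eremophilane numbering) by an anionic oxy-Cope retron. The step uses the cis ring fusion, C5 quaternary methyl next to C10–H, together with the C3 oxygen of ring A and the adjacent C8/C9 oxidation sites of ring B: reconnecting C3 to C8 reveals a bridged 3-hydroxy-1,5-diene. A single [3,3] shift of the potassium alkoxide of this 2-vinylbicyclo[2.2.2]oct-5-en-2-ol makes C1–C10, cleaves C3–C8, closes ring A, fixes C10 and unveils the C3 ketone and a C8=C9 alkene. The precursor is the vinyl carbinol of an (S)-o-quinol/acrylic acid Diels–Alder adduct, kept as the free carboxylic acid.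

Key step: step 4

Remark (numbering): eremophilane numbering (C1–C15) labels the atoms of every intermediate, the bicycles included; β is the face of the C5 methyl.
Remark (spectator group): C7 carries a free carboxylic acid. Its carboxylate is inert to the Grignard reagent, has no C7–H that KH or the product enolate can remove, survives Li/NH3 and gives the methyl ketone with MeLi in one step.
Remark (C4): C4 is α to the C3 carbonyl before and after step 4. It is therefore left in its kinetic configuration (methyl on the C6–C7 side, which also screens the wrong carbonyl face in step 3) and is set for good by equilibration in step 4.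
Assumption: the sense of induction of the chiral iodane is not predicted; the atropisomer meant in step 1 is the one that furnishes the (S)-quinol.

Step 1
Reactants: 1 2,3-dimethylphenol; 2 acrylic acid
Product: 4 bicyclic α-ketol acid (C7-CO2H endo; C4-OH on the side of the C6–C7 bridge), via (S)-o-quinol 3 (not isolated)
Conditions: chiral 2,2′-diiodyl-1,1′-binaphthyl (1.1 equiv), CH2Cl2, −78 → −20 °C; then acrylic acid (25 equiv), BHT, −20 °C → rt
Reagents that add atoms: 2,2′-diiodyl-1,1′-binaphthyl (oxygen donor; single atropisomer, not encoded), O=I(=O)c1ccc2ccccc2c1-c1c(I(=O)=O)ccc2ccccc12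
Why: Hydroxylative phenol dearomatisation by the chiral λ5-iodane places oxygen on the methyl-bearing ortho carbon to give the (S)-quinol (reagent control), which acrylic acid traps in a Diels–Alder reaction on the hydroxyl-bearing face with ortho (C7 bonded to C8) and endo orientation, so that the quinol centre dictates C5, C7 and C8.

Step 2
Reactants: 4 bicyclic α-ketol acid
Product: 5 bicyclic keto acid (C4-H; C4 methyl on the side of the C6–C7 bridge)
Conditions: SmI2 (4 equiv), THF/MeOH, −78 → 0 °C
Reagents that add atoms: none
Why: SmI2 reductive cleavage of the α-ketol C–O bond via the ketyl and the enolate, whose protonation on the more open etheno face is expected to leave the C4 methyl on the side of the C6–C7 bridge; this centre is provisional and is reset in step 4.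

Step 3
Reactants: 5 bicyclic keto acid; 6 vinylmagnesium bromide
Product: 7 vinyl carbinol acid (vinyl and CO2H syn to C9=C10; C3-OH and C4 methyl on the side of the C6–C7 bridge)
Conditions: CH2=CHMgBr (3.5 equiv), CeCl3, THF, −78 → 0 °C; aq. NH4Cl
Reagents that add atoms: none
Why: Cerium-mediated Grignard 1,2-addition to the ketone (the carboxylate is inert), with the vinyl group delivered to the etheno face because the other face is screened by the C4 methyl and the inward C7–H, which sets C3 with vinyl syn to C9=C10.

Step 4
Reactants: 7 vinyl carbinol acid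
Product: 10 4β,5β-dimethyl-3-oxo-10βH-cis-octal-8-ene-7β-carboxylic acid, via dipotassium enolate 8 (not isolated), via 4-epi keto carboxylate 9 (not isolated)
Conditions: KH (3 equiv), 18-crown-6 (2.2 equiv), THF, 0 → 45 °C; then MeOH, 40 °C; aq. HCl to pH 3
Reagents that add atoms: none
Why: KH makes the carboxylate/alkoxide dianion, and the alkoxide-accelerated concerted [3,3] shift of the 1,5-diene C1=C2–C3(O−)–C8–C9=C10 runs through the boat array imposed by the bicycle, making C1–C10 while C3–C8 breaks and leaving the C2=C3 enolate 8. The closest known reaction type is the anionic oxy-Cope rearrangement of 2-vinylbicyclo[2.2.2]oct-5-en-2-ols to cis-fused octalenones. Ring A (C1–C2–C3–C4–C5–C10) is closed by this sigmatropic bond formation itself, suprafacially on both allyl halves within a six-membered boat transition state, not by a separate cyclisation. The new centre C10 is controlled by the cage: the vinyl terminus can reach C10 only on the face turned toward the C3–C4 bridge, which puts H10 cis to the C5 methyl, while C5 and C7 pass through unchanged. The step needs the vinyl group syn to C9=C10 (set in step 3) and no competing acidic C–H, which the carboxylate secures because C7–H next to CO2K is not removed and the C8=C9 double bond cannot move into conjugation. Methanol then turns the enolate into ketone 9, and the methoxide formed equilibrates C4 through the C3 enolate to the cis-4,5-dimethyl arrangement of 10, whose C4 methyl is equatorial whereas the epimer suffers a 1,3-diaxial contact with C9 or with the C7 carboxyl.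

Step 5
Reactants: 10 keto acid
Product: 11 3α-hydroxy-4β,5β-dimethyl-10βH-cis-octal-8-ene-7β-carboxylic acid
Conditions: Li, NH3(l)/THF, t-BuOH, −78 → −33 °C; NH4Cl
Reagents that add atoms: none
Why: Dissolving-metal ketone reduction, in which protonation of the ketyl-derived carbanion under thermodynamic control gives the equatorial 3α-alcohol trans to the C4 methyl (a hydride would enter equatorially because the axial C5 methyl blocks the axial path), while the carboxylate and the isolated alkene are untouched.

Step 6
Reactants: 11 hydroxy acid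
Product: 12 3α,8β,9β-trihydroxy-4β,5β-dimethyl-10βH-cis-decalin-7β-carboxylic acid
Conditions: OsO4 (cat.), NMO, acetone/H2O, rt
Reagents that add atoms: N-methylmorpholine N-oxide, C[N+]1([O-])CCOCC1; water, O
Why: Osmium-catalysed syn-dihydroxylation, which should take place on the convex β-face of C8=C9 because ring A and the axial C4–C5 bond screen the α-face, setting C8 and C9 as the 8β,9β-cis-diol.

Step 7
Reactants: 12 triol acid
Product: 13 8β,9β-O-isopropylidene acetal of 12
Conditions: Me2C(OMe)2, PPTS (cat.), acetone, rt
Reagents that add atoms: 2,2-dimethoxypropane, COC(C)(C)OC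
Why: Acid-catalysed acetal exchange, which forms the five-membered dioxolane only on the cis-vicinal diol and leaves the isolated C3 hydroxyl free after work-up.

Step 8
Reactants: 13 acetonide acid; 14 methyllithium
Product: 15 7β-acetyl-8β,9β-(isopropylidenedioxy)-4β,5β-dimethyl-10βH-cis-decalin-3α-ol
Conditions: MeLi (5 equiv), THF, 0 °C → rt; inverse quench into cold aq. NH4Cl
Reagents that add atoms: none
Why: Addition of methyllithium to the lithium carboxylate gives a gem-diolate that releases the methyl ketone only on quenching, so that over-addition is avoided and C7 keeps its equatorial β configuration.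

Step 9
Reactants: 15 methyl ketone
Product: 16 8β,9β-(isopropylidenedioxy)-10βH-eremophil-11-en-3α-ol
Conditions: Ph3PCH3Br, KOtBu, THF, 0 °C → rt
Reagents that add atoms: methyltriphenylphosphonium bromide, C[P+](c1ccccc1)(c1ccccc1)c1ccccc1.[Br-]
Why: Wittig methylenation of the methyl ketone (excess ylide takes up the free hydroxyl), with C7 remaining the equatorial and thermodynamically preferred epimer.

Step 10
Reactants: 16 isopropenyl alcohol; 17 angelic acid
Product: 18 3α-angeloyloxy-8β,9β-(isopropylidenedioxy)-10βH-eremophil-11-ene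
Conditions: 17, 2,4,6-Cl3C6H2COCl, Et3N, PhMe, rt; then 16, 80 °C
Reagents that add atoms: none
Why: Yamaguchi esterification through the preformed mixed anhydride, which acylates the equatorial C3 hydroxyl without a nucleophilic catalyst and therefore without Z to E isomerisation of the angeloyl group.

Step 11
Reactants: 18 angelate acetonide
Product: 19 3α-angeloyloxy-10βH-eremophil-11-ene-8β,9β-diol
Conditions: AcOH/H2O (4:1), 40 °C
Reagents that add atoms: none
Why: Acid-catalysed hydrolysis of the dioxolane under conditions (aqueous acetic acid) that leave the angelate ester and the isopropenyl group intact.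

Step 12
Reactants: 19 angelate diol; 17 angelic acid
Product: 21 3α,9β-bis(angeloyloxy)-10βH-eremophil-11-en-8β-ol, via stannylene acetal 20 (not isolated)
Conditions: Bu2SnO, PhMe, reflux (−H2O); then angeloyl chloride [17 + Me2C=C(Cl)NMe2, CH2Cl2, 0 °C], 0 °C → rt
Reagents that add atoms: none
Why: Stannylene-acetal-directed monoacylation of the cis-diol, which takes place at the equatorial oxygen O9 and leaves the axial C8 hydroxyl free, under base-free conditions that preserve the Z geometry of the angeloyl chloride.

Step 13
Reactants: 21 bis-angelate alcohol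
Product: 22 3α,9β-bis(angeloyloxy)-10βH-eremophil-11-en-8-one (target)
Conditions: Dess–Martin periodinane, NaHCO3, CH2Cl2, rt
Reagents that add atoms: none
Why: Dess–Martin oxidation of the remaining axial C8 alcohol to the ketone under buffered neutral conditions that neither epimerise C7 or C9 nor move the isopropenyl double bond into conjugation.

Compound list
1 | 2,3-dimethylphenol | Cc1cccc(O)c1C | starting material
2 | acrylic acid | C=CC(=O)O | starting material
3 | (S)-6-hydroxy-5,6-dimethylcyclohexa-2,4-dien-1-one (o-quinol; not isolated) | O=C1C=CC=C(C)[C@]1(C)O | intermediate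
4 | 5-hydroxy-4,5-dimethyl-6-oxobicyclo[2.2.2]oct-7-ene-2-carboxylic acid; CO2H syn to the alkene bridge (endo), OH syn to the CO2H-bearing bridge (eremophilane labels: C3 ketone, C4(OH)Me, C5 bridgehead Me, C7-CO2H) | OC(=O)[C@H]1C[C@@]2(C)C=C[C@@H]1C(=O)[C@@]2(C)O | intermediate
5 | 4,5-dimethyl-6-oxobicyclo[2.2.2]oct-7-ene-2-carboxylic acid; CO2H syn to the alkene bridge, 5-methyl (C4 of the eremophilane) syn to the CO2H-bearing bridge | OC(=O)[C@H]1C[C@@]2(C)C=C[C@@H]1C(=O)[C@H]2C | intermediate
6 | vinylmagnesium bromide | C=C[Mg]Br | starting material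
7 | 6-ethenyl-6-hydroxy-4,5-dimethylbicyclo[2.2.2]oct-7-ene-2-carboxylic acid; vinyl and CO2H syn to the alkene bridge, OH and 5-methyl syn to the CO2H-bearing bridge (key-step precursor) | OC(=O)[C@H]1C[C@@]2(C)C=C[C@@H]1[C@](O)(C=C)[C@H]2C | intermediate
8 | dipotassium salt of the C2=C3 enolate of the 4-epi (4α-methyl) cis-octalenone carboxylic acid (not isolated) | [K+].[K+].[O-]C(=O)[C@H]1C[C@@]2(C)[C@H](CC=C([O-])[C@H]2C)C=C1 | intermediate
9 | potassium 4α,5β-dimethyl-3-oxo-10βH-cis-octal-8-ene-7β-carboxylate (4-epimer; not isolated) | [K+].[O-]C(=O)[C@H]1C[C@@]2(C)[C@H](CCC(=O)[C@H]2C)C=C1 | intermediate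
10 | 4β,5β-dimethyl-3-oxo-10βH-cis-octal-8-ene-7β-carboxylic acid (key-step product) | OC(=O)[C@H]1C[C@@]2(C)[C@H](CCC(=O)[C@@H]2C)C=C1 | intermediate
11 | 3α-hydroxy-4β,5β-dimethyl-10βH-cis-octal-8-ene-7β-carboxylic acid | OC(=O)[C@H]1C[C@@]2(C)[C@H](CC[C@@H](O)[C@@H]2C)C=C1 | intermediate
12 | 3α,8β,9β-trihydroxy-4β,5β-dimethyl-10βH-cis-decalin-7β-carboxylic acid | OC(=O)[C@H]1C[C@@]2(C)[C@H](CC[C@@H](O)[C@@H]2C)[C@@H](O)[C@H]1O | intermediate
13 | 3α-hydroxy-8β,9β-(isopropylidenedioxy)-4β,5β-dimethyl-10βH-cis-decalin-7β-carboxylic acid | OC(=O)[C@H]1C[C@@]2(C)[C@H](CC[C@@H](O)[C@@H]2C)[C@H]3OC(C)(C)O[C@@H]13 | intermediate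
14 | methyllithium | [Li]C | starting material
15 | 7β-acetyl-8β,9β-(isopropylidenedioxy)-4β,5β-dimethyl-10βH-cis-decalin-3α-ol | CC(=O)[C@H]1C[C@@]2(C)[C@H](CC[C@@H](O)[C@@H]2C)[C@H]3OC(C)(C)O[C@@H]13 | intermediate
16 | 8β,9β-(isopropylidenedioxy)-10βH-eremophil-11-en-3α-ol | C=C(C)[C@H]1C[C@@]2(C)[C@H](CC[C@@H](O)[C@@H]2C)[C@H]3OC(C)(C)O[C@@H]13 | intermediate
17 | angelic acid, (Z)-2-methylbut-2-enoic acid | C/C=C(/C)C(=O)O | starting material
18 | 3α-angeloyloxy-8β,9β-(isopropylidenedioxy)-10βH-eremophil-11-ene | C=C(C)[C@H]1C[C@@]2(C)[C@H](CC[C@@H](OC(=O)/C(C)=C\C)[C@@H]2C)[C@H]3OC(C)(C)O[C@@H]13 | intermediate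
19 | 3α-angeloyloxy-10βH-eremophil-11-ene-8β,9β-diol | C=C(C)[C@H]1C[C@@]2(C)[C@H](CC[C@@H](OC(=O)/C(C)=C\C)[C@@H]2C)[C@@H](O)[C@H]1O | intermediate
20 | 8β,9β-O-dibutylstannylene acetal of 19 (not isolated) | C=C(C)[C@H]1C[C@@]2(C)[C@H](CC[C@@H](OC(=O)/C(C)=C\C)[C@@H]2C)[C@H]3O[Sn](CCCC)(CCCC)O[C@@H]13 | intermediate
21 | 3α,9β-bis(angeloyloxy)-10βH-eremophil-11-en-8β-ol | C=C(C)[C@H]1C[C@@]2(C)[C@H](CC[C@@H](OC(=O)/C(C)=C\C)[C@@H]2C)[C@@H](OC(=O)/C(C)=C\C)[C@H]1O | intermediate
22 | (3R,4R,5R,7R,9R,10S)-3,9-bis[(Z)-2-methylbut-2-enoyloxy]eremophil-11-en-8-one (3α,9β-diangelate, 10βH) | C=C(C)[C@H]1C[C@@]2(C)[C@H](CC[C@@H](OC(=O)/C(C)=C\C)[C@@H]2C)[C@@H](OC(=O)/C(C)=C\C)C1=O | target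

Total step count: 13. Longest linear sequence: 13 steps (from 1).

Steps most likely to fail

Step 1. The oxygen transfer may discriminate the two faces poorly, oxygen may be delivered to the unsubstituted ortho carbon, or the quinol may dimerise faster than it is trapped. The fallback sets out from 1 and 2 and returns at 5. Wessely acetoxylation of 1 (Pb(OAc)4, AcOH) should give the racemic, non-dimerising quinol acetate 6-acetoxy-5,6-dimethylcyclohexa-2,4-dien-1-one F1. Cycloaddition with 2 (neat, 60–80 °C, BHT) on the acetoxy-bearing face should give the racemic endo acetoxy keto acid F2. Crystallisation with 1-phenylethylamine should give the diastereomerically pure ammonium salt F3 of the required enantiomer; the amine is taken as whichever antipode forms the less soluble salt with that enantiomer. Acidification frees the single enantiomer of F2, and SmI2 in THF/MeOH, which cleaves α-acetoxy ketones more readily than α-ketols, should then deliver 5.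

Step 4. Poor solubility or tight ion pairing of the dipotassium salt may slow the sigmatropic shift, so that fragmentation of the alkoxide competes or the C4 equilibration stays incomplete. The fallback sets out from 7 and returns at 10. Silylation of the hydroxyl and carboxyl groups (TMSCl, imidazole, CH2Cl2) should give the bis(trimethylsilyl) derivative F4. The neutral siloxy-Cope rearrangement (o-dichlorobenzene, 200 °C, sealed tube) should give the trimethylsilyl enol ether F5. K2CO3 in MeOH then removes both silyl groups and equilibrates C4, and acidification gives 10.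

Step 12. Acylation may occur on the wrong oxygen or on both, the acyl group may migrate between the cis oxygens, or the angeloyl group may isomerise from Z to E. The fallback sets out from 19 and returns at 22. Silylation of the equatorial C9 hydroxyl (TESCl, imidazole, −20 °C) should give the 9-O-triethylsilyl ether F6. Dess–Martin oxidation of the axial C8 alcohol should give the 8-ketone F7. HF·pyridine should release the α-ketol F8, and Yamaguchi angeloylation of its single hydroxyl gives 22.

Further compounds
F1 | step 1 | racemic 6-acetoxy-5,6-dimethylcyclohexa-2,4-dien-1-one | CC(=O)OC1(C)C(C)=CC=CC1=O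
F2 | step 1 | racemic 5-acetoxy-4,5-dimethyl-6-oxobicyclo[2.2.2]oct-7-ene-2-carboxylic acid, CO2H endo, acetoxy syn to the CO2H-bearing bridge (required enantiomer drawn) | OC(=O)[C@H]1C[C@@]2(C)C=C[C@@H]1C(=O)[C@@]2(C)OC(C)=O
F3 | step 1 | 1-phenylethylammonium salt of the required enantiomer of F2 (amine stereocentre left unspecified in the SMILES) | [O-]C(=O)[C@H]1C[C@@]2(C)C=C[C@@H]1C(=O)[C@@]2(C)OC(C)=O.CC([NH3+])c1ccccc1
F4 | step 4 | trimethylsilyl ester and trimethylsilyl ether of 7 | C[Si](C)(C)OC(=O)[C@H]1C[C@@]2(C)C=C[C@@H]1[C@](O[Si](C)(C)C)(C=C)[C@H]2C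
F5 | step 4 | trimethylsilyl 4α,5β-dimethyl-3-(trimethylsilyloxy)-10βH-cis-octala-2,8-diene-7β-carboxylate | C[Si](C)(C)OC(=O)[C@H]1C[C@@]2(C)[C@H](CC=C(O[Si](C)(C)C)[C@H]2C)C=C1
F6 | step 12 | 3α-angeloyloxy-9β-(triethylsilyloxy)-10βH-eremophil-11-en-8β-ol | C=C(C)[C@H]1C[C@@]2(C)[C@H](CC[C@@H](OC(=O)/C(C)=C\C)[C@@H]2C)[C@@H](O[Si](CC)(CC)CC)[C@H]1O
F7 | step 12 | 3α-angeloyloxy-9β-(triethylsilyloxy)-10βH-eremophil-11-en-8-one | C=C(C)[C@H]1C[C@@]2(C)[C@H](CC[C@@H](OC(=O)/C(C)=C\C)[C@@H]2C)[C@@H](O[Si](CC)(CC)CC)C1=O
F8 | step 12 | 3α-angeloyloxy-9β-hydroxy-10βH-eremophil-11-en-8-one | C=C(C)[C@H]1C[C@@]2(C)[C@H](CC[C@@H](OC(=O)/C(C)=C\C)[C@@H]2C)[C@@H](O)C1=O
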